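I cannot read the ratio of other capture product to target at 0.25 s from any run, because the first reading comes 120 times later. I bracket it.

common to all: starting material 0.075 M

| run | first nucleophile | second nucleophile | remark | time |
|---|---|---|---|---|
| north-east | 2 equiv | 0.55 equiv | run made earlier |  |
| north-west | 2 equiv | 0.83 equiv | run made earlier |  |
| flask | 2.00 equiv | 1.10 equiv |  | 6.0 min |

| run | time / min | other capture product / % | target / % |
|---|---|---|---|
| north-east | 0.500 | 1 | 20 |
| north-east | 1.33 | 0 | 16 |
| north-east | 2.50 | 4 | 12 |
| north-east | 4.00 | 2 | 11 |
| north-east | 6.00 | 2 | 5 |
| north-east | 8.00 | 4 | 5 |
| north-west | 1.33 | 3 | 20 |
| north-west | 2.50 | 2 | 15 |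
| north-west | 4.00 | 4 | 10 |
| north-west | 5.00 | 1 | 8 |
| north-west | 6.00 | 1 | 6 |
| north-west | 8.00 | 4 | 6 |

(standard deviation of a reading: 1.5 percentage points)

- a species is counted by the starting material in it: one idle adduct counts as two
- amounts and yields of target count idle adduct too
- on the list of suspects stand: first nucleophile + target -> over-reaction product; second nucleophile + intermediate -> other capture product; intermediate -> solvolysis product; first nucleophile + intermediate -> target; starting material -> intermediate; starting material + target <-> idle adduct
- in an amount of target, one idle adduct counts as one target

1. ratio of other capture product to target at 0.25 s
2. ratio of other capture product to target at 6.0 min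

The other capture product wanders within the scatter, so I replace its curve by its mean. Pooled over 12 readings, that is a share of 0.0338 of the starting material per equivalent of second nucleophile, give or take 0.00628. For early target I take the reading 20% as a floor; back to the start along their own decay, the two runs give 21.9% and 25.4%. Reading the early ratio as totals formed, high capture over the floor bounds this flask's early ratio from above at 0.221; low capture over the highest target bounds it from below at 0.119.

Both captures are suspected of drawing on one intermediate, so I carry the selectivity factor, the early ratio divided by the charged ratio of second to first nucleophile: 0.286. It gives this flask 0.157 at 0.25 s. With the two readings of target at 6.0 min, I get 0.676 there.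

The forecast says 0.17 and 0.7, calling the first “the kinetic capture ratio”; its early value lies inside my bracket, above my own 0.157.

The flask gives 0.175 and 0.635.

    first nucleophile + target → over-reaction product (k = 0.0280 /M/s)
    second nucleophile + intermediate → other capture product (k = 13.0 /M/s)
    intermediate → solvolysis product (k = 19.0 /s)
    first nucleophile + intermediate → target (k = 41.0 /M/s)
    starting material → intermediate (k = 0.280 /s)
    starting material + target ⇌ idle adduct, settled at all times (K = 13.0 /M)

Just after the start, this flask's intermediate goes to solvolysis product 3.1 times as fast as to target. By 6.0 min, 73.5% of the charge has gone that way. With 2.80 equiv of second nucleophile, the factor gives 0.400 at 0.25 s; that neighbour flask computes to 0.445.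

(The earlier runs and the new flask stem from a simulated flask with constants of no real substance, and the scatter is random.)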